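**Plan**
- Retrosynthetic cuts, in order: ring D at O–C15 (alkynol cycloisomerisation); ring C at O9–C13 (epoxide opening by the C9 hydroxyl); the C6–O and C9–O bonds together (O2 bridge across a ring-B diene); the side chain at C12–C13 (sp3–sp2 coupling).
- Enabling feature: ring B carries oxygen at C6 and C9, 1,4 across C7–C8, plus oxygen at C7. A 7-silyloxy-6,8-diene therefore maps onto the target once O2 bridges C6 and C9, and the C7 silyl enol ether later becomes the ketone.
- Forward order: rings A and B come from (+)-sclareolide; the side chain is coupled on and made into an epoxy alkyne; the diene is photooxygenated and the peroxide opened; ring C closes, C6 is reduced and acetylated, C7 is unmasked, and ring D closes last.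
- Stereochemistry: C5 and C10 from sclareolide; C13 from Sharpless epoxidation then inversion; C9 from α-face cycloaddition; C6 from α-face hydride delivery; C8 from ketonisation to the equatorial methyl.

Key step: step 10

Remark: labdane numbering is used (C17 on C8, C20 on C10, C16 on C13); the target is read as (13R)-6β-acetoxy-9α,13:15,16-diepoxylabd-14-en-7-one with C17 α (H8 β), 5α-H and 10β-methyl.

Step 1
Reactants: 1 (+)-sclareolide
Product: 2 methyl 13,14,15,16-tetranorlabd-8-en-12-oate
Conditions: H2SO4 (conc.), MeOH, 25 → 65 °C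
Reagents that add atoms: methanol CO
Why: Acid-mediated lactone opening with ionisation at tertiary C8, Fischer esterification and E1 elimination under equilibrating conditions should favour the tetrasubstituted Δ8(9) olefin (minor isomers to be removed on AgNO3-impregnated silica), with C5 and C10 untouched.

Step 2
Reactants: 2 methyl 13,14,15,16-tetranorlabd-8-en-12-oate
Product: 3 13,14,15,16-tetranorlabd-8-en-12-ol
Conditions: LiAlH4, THF, 0 °C
Reagents that add atoms: none
Why: Hydride reduction of the ester to the primary alcohol is routine and leaves the tetrasubstituted olefin alone.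

Step 3
Reactants: 3 13,14,15,16-tetranorlabd-8-en-12-ol
Product: 4 12-bromo-13,14,15,16-tetranorlabd-8-ene
Conditions: CBr4, PPh3, CH2Cl2, 0 °C
Reagents that add atoms: tetrabromomethane BrC(Br)(Br)Br
Why: Appel bromination displaces the oxyphosphonium of the unhindered primary alcohol by SN2 and gives a halide that is inert to the next oxidation.

Step 4
Reactants: 4 12-bromo-13,14,15,16-tetranorlabd-8-ene
Product: 5 12-bromo-13,14,15,16-tetranorlabd-8-en-7-one
Conditions: CrO3, 3,5-dimethylpyrazole, CH2Cl2, −20 °C
Reagents that add atoms: chromium trioxide O=[Cr](=O)=O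
Why: Allylic oxidation with the CrO3–3,5-dimethylpyrazole complex should select the ring methylene C7, because C11 is flanked by quaternary C10 and deactivated by the bromine and C17 is only a primary methyl, giving the conjugated 8-en-7-one.

Step 5
Reactants: 5 12-bromo-13,14,15,16-tetranorlabd-8-en-7-one; 6 2-bromoprop-2-en-1-ol
Product: 8 14-hydroxy-15-norlabda-8,13(16)-dien-7-one, via alkylzinc bromide 7 (not isolated)
Conditions: Zn dust, I2 (5 mol%), DMA, 70 °C; then 6, Pd(OAc)2 (2 mol%), SPhos (4 mol%), THF, 25 °C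
Reagents that add atoms: none
Why: Direct zinc insertion into the primary bromide tolerates the enone, and Negishi coupling with the alkenyl bromide under Pd(OAc)2/SPhos, a system that tolerates free hydroxyl groups, forms the C12–C13 sp3–sp2 bond.

Step 6
Reactants: 8 14-hydroxy-15-norlabda-8,13(16)-dien-7-one
Product: 9 (13S)-13,16-epoxy-14-hydroxy-15-norlabd-8-en-7-one
Conditions: Ti(OiPr)4 (10 mol%), L-(+)-diethyl tartrate (12 mol%), t-BuOOH, 4 Å molecular sieves, CH2Cl2, −20 °C
Reagents that add atoms: tert-butyl hydroperoxide CC(C)(C)OO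
Why: Sharpless asymmetric epoxidation of the 2-substituted allylic alcohol with the L-(+)-tartrate sets C13 as S under reagent control, while the electron-poor tetrasubstituted enone olefin is inert to the titanium–peroxide system.

Step 7
Reactants: 9 (13S)-13,16-epoxy-14-hydroxy-15-norlabd-8-en-7-one
Product: 10 (13R)-13,16-epoxy-7-oxo-15-norlabd-8-en-14-al
Conditions: Dess–Martin periodinane, pyridine, CH2Cl2, 0 → 25 °C
Reagents that add atoms: none
Why: Dess–Martin oxidation under pyridine buffering gives the non-enolisable epoxy aldehyde without opening the epoxide (the descriptor changes by priority only, not by geometry).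

Step 8
Reactants: 10 (13R)-13,16-epoxy-7-oxo-15-norlabd-8-en-14-al; 11 dimethyl (1-diazo-2-oxopropyl)phosphonate
Product: 13 (13S)-13,16-epoxylabd-8-en-14-yn-7-one, via dimethyl (diazomethyl)phosphonate 12 (not isolated)
Conditions: 11, K2CO3, MeOH, 0 → 25 °C
Reagents that add atoms: none
Why: Seyferth–Gilbert homologation in its Ohira–Bestmann form converts the aldehyde into the terminal alkyne under mild carbonate/methanol conditions, and quaternary C13 cannot epimerise.

Step 9
Reactants: 13 (13S)-13,16-epoxylabd-8-en-14-yn-7-one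
Product: 15 (13S)-7-(tert-butyldimethylsilyloxy)-13,16-epoxylabda-6,8-dien-14-yne, via lithium dienolate 14 (not isolated)
Conditions: LiN(SiMe3)2 (1.05 equiv), THF, −78 °C; then t-BuMe2SiOTf, −78 °C; Et3N quench
Reagents that add atoms: tert-butyldimethylsilyl trifluoromethanesulfonate CC(C)(C)[Si](C)(C)OS(=O)(=O)C(F)(F)F
Why: Kinetic enolisation with the hindered amide removes the α′ proton at C6 in preference to the γ protons at C11 and the far less acidic alkyne C–H, and O-silylation of the cross-conjugated dienolate gives the homoannular 2-silyloxy diene.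

Step 10
Reactants: 15 (13S)-7-(tert-butyldimethylsilyloxy)-13,16-epoxylabda-6,8-dien-14-yne
Product: 16 (13S)-7-(tert-butyldimethylsilyloxy)-6α,9α-epidioxy-13,16-epoxylabd-7-en-14-yne
Conditions: O2, 5,10,15,20-tetraphenylporphyrin (cat.), visible light, CH2Cl2, −78 °C
Reagents that add atoms: dioxygen O=O
Why: Energy transfer from the excited porphyrin gives singlet oxygen, which adds in a concerted suprafacial [4+2] cycloaddition to C6 and C9 of the cisoid ring-B diene and forms both C–O bonds at once. The closest known reaction type is the sensitised photooxygenation of homoannular dienes (steroid 5,7-dienes, 2-silyloxycyclohexa-1,3-dienes) to 2,3-dioxabicyclo[2.2.2]oct-5-enes. The new six-membered peroxide ring across ring B is closed by the cycloaddition itself. Both new stereocentres, C6 and C9, are fixed by attack on the α face, because the axial C20 methyl on C10 and the axial 4β methyl cover the β face. The step needs cycloaddition to win over ene reaction at the allylic hydrogens of the tetrasubstituted C8=C9 bond and over silyl-transfer ene reaction of the enol ether; the diene locked s-cis in one ring, made electron-rich by the 7-silyloxy group, and the low temperature should secure this. The epoxide and the terminal alkyne do not react with singlet oxygen.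

Step 11
Reactants: 16 (13S)-7-(tert-butyldimethylsilyloxy)-6α,9α-epidioxy-13,16-epoxylabd-7-en-14-yne
Product: 17 (13S)-7-(tert-butyldimethylsilyloxy)-13,16-epoxy-9α-hydroxylabd-7-en-14-yn-6-one
Conditions: Et3N, CH2Cl2, 0 → 25 °C
Reagents that add atoms: none
Why: In this Kornblum–DeLaMare rearrangement the amine removes the only hydrogen on a peroxide-bearing carbon (H6), so the O–O bond breaks to the C6 ketone and the tertiary 9α-hydroxyl with C9 unchanged, leaving the silyl enol ether as a robust 2-silyloxy enone.

Step 12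
Reactants: 17 (13S)-7-(tert-butyldimethylsilyloxy)-13,16-epoxy-9α-hydroxylabd-7-en-14-yn-6-one
Product: 19 (13R)-7-(tert-butyldimethylsilyloxy)-9α,13-epoxy-16-(triethylsilyloxy)labd-7-en-14-yn-6-one, via primary alcohol 18 (not isolated)
Conditions: camphorsulfonic acid (10 mol%), CH2Cl2, 0 °C; then imidazole, Et3SiCl, 0 → 25 °C
Reagents that add atoms: chlorotriethylsilane CC[Si](Cl)(CC)CC
Why: Acid-catalysed 5-exo-tet epoxide-opening etherification at the more substituted, propargylic carbon proceeds with inversion (13S epoxide to 13R ether) and closes ring C, and the freed primary C16 hydroxyl is silylated in the same flask so that it cannot compete in the later acetylation.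

Step 13
Reactants: 19 (13R)-7-(tert-butyldimethylsilyloxy)-9α,13-epoxy-16-(triethylsilyloxy)labd-7-en-14-yn-6-one
Product: 20 (13R)-7-(tert-butyldimethylsilyloxy)-9α,13-epoxy-16-(triethylsilyloxy)labd-7-en-14-yn-6β-ol
Conditions: iBu2AlH, CH2Cl2, −78 °C; aqueous potassium sodium tartrate work-up
Reagents that add atoms: none
Why: 1,2-Reduction by the bulky aluminium hydride occurs from the α face because the β face of C6 is screened by the syn-axial C20 and 4β methyls, which sets the axial 6β-alcohol, and the fully substituted β-carbon rules out conjugate reduction.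

Step 14
Reactants: 20 (13R)-7-(tert-butyldimethylsilyloxy)-9α,13-epoxy-16-(triethylsilyloxy)labd-7-en-14-yn-6β-ol
Product: 21 (13R)-6β-acetoxy-7-(tert-butyldimethylsilyloxy)-9α,13-epoxy-16-(triethylsilyloxy)labd-7-en-14-yne
Conditions: Ac2O, DMAP, pyridine, 40 °C
Reagents that add atoms: acetic anhydride CC(=O)OC(C)=O
Why: DMAP-catalysed acylation is strong enough for the hindered axial allylic alcohol, and the silyl ethers, the tertiary ether and the alkyne are inert to it.

Step 15
Reactants: 21 (13R)-6β-acetoxy-7-(tert-butyldimethylsilyloxy)-9α,13-epoxy-16-(triethylsilyloxy)labd-7-en-14-yne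
Product: 22 (13R)-6β-acetoxy-9α,13-epoxy-16-hydroxylabd-14-yn-7-one (C17 α)
Conditions: Bu4NF, AcOH (1:1), THF, 0 → 25 °C
Reagents that add atoms: none
Why: Buffered fluoride desilylation removes both silyl groups, and the freed enol should ketonise by axial protonation at C8 from the β face so that C17 becomes equatorial (α), the favoured arrangement that avoids a syn-axial clash with C20 and the 6β-acetate, while the acetic acid buffer suppresses enolate-mediated acetyl migration and β-elimination of the C9 ether.

Step 16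
Reactants: 22 (13R)-6β-acetoxy-9α,13-epoxy-16-hydroxylabd-14-yn-7-one
Product: 23 (13R)-6β-acetoxy-9α,13:15,16-diepoxylabd-14-en-7-one (target)
Conditions: Mo(CO)6 (30 mol%), Me3NO (30 mol%), Et3N, Et2O, 25 °C; chromatography on Et3N-deactivated silica
Reagents that add atoms: none
Why: In this alkynol cycloisomerisation the terminal alkyne rearranges on Mo(CO)5(NEt3) to a molybdenum vinylidene that the C16 hydroxyl traps at C15 (formal 5-endo-dig closure of the but-3-yn-1-ol unit), and protodemetalation gives the 2,3-dihydrofuran under amine-buffered conditions that spare the acid-labile spiro enol ether.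

**Compound list**
1 | (+)-sclareolide | C[C@]12CCCC([C@@H]1CC[C@@]3([C@@H]2CC(=O)O3)C)(C)C | starting material
2 | methyl 13,14,15,16-tetranorlabd-8-en-12-oate | C1CC(C)=C(CC(=O)OC)[C@@]2(C)CCCC(C)(C)[C@H]12 | intermediate
3 | 13,14,15,16-tetranorlabd-8-en-12-ol | C1CC(C)=C(CCO)[C@@]2(C)CCCC(C)(C)[C@H]12 | intermediate
4 | 12-bromo-13,14,15,16-tetranorlabd-8-ene | C1CC(C)=C(CCBr)[C@@]2(C)CCCC(C)(C)[C@H]12 | intermediate
5 | 12-bromo-13,14,15,16-tetranorlabd-8-en-7-one | C1C(=O)C(C)=C(CCBr)[C@@]2(C)CCCC(C)(C)[C@H]12 | intermediate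
6 | 2-bromoprop-2-en-1-ol | OCC(Br)=C | starting material
7 | (7-oxo-13,14,15,16-tetranorlabd-8-en-12-yl)zinc bromide | C1C(=O)C(C)=C(CC[Zn]Br)[C@@]2(C)CCCC(C)(C)[C@H]12 | intermediate (not isolated)
8 | 14-hydroxy-15-norlabda-8,13(16)-dien-7-one | C1C(=O)C(C)=C(CCC(=C)CO)[C@@]2(C)CCCC(C)(C)[C@H]12 | intermediate
9 | (13S)-13,16-epoxy-14-hydroxy-15-norlabd-8-en-7-one | C1C(=O)C(C)=C(CC[C@]3(CO)CO3)[C@@]2(C)CCCC(C)(C)[C@H]12 | intermediate
10 | (13R)-13,16-epoxy-7-oxo-15-norlabd-8-en-14-al | C1C(=O)C(C)=C(CC[C@]3(C=O)CO3)[C@@]2(C)CCCC(C)(C)[C@H]12 | intermediate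
11 | dimethyl (1-diazo-2-oxopropyl)phosphonate | COP(=O)(OC)C(=[N+]=[N-])C(C)=O | starting material
12 | dimethyl (diazomethyl)phosphonate | COP(=O)(OC)C=[N+]=[N-] | intermediate (not isolated)
13 | (13S)-13,16-epoxylabd-8-en-14-yn-7-one | C1C(=O)C(C)=C(CC[C@]3(C#C)CO3)[C@@]2(C)CCCC(C)(C)[C@H]12 | intermediate
14 | lithium (13S)-13,16-epoxylabda-6,8-dien-14-yn-7-olate | C1=C(O[Li])C(C)=C(CC[C@]3(C#C)CO3)[C@@]2(C)CCCC(C)(C)[C@H]12 | intermediate (not isolated)
15 | (13S)-7-(tert-butyldimethylsilyloxy)-13,16-epoxylabda-6,8-dien-14-yne | C1=C(O[Si](C)(C)C(C)(C)C)C(C)=C(CC[C@]3(C#C)CO3)[C@@]2(C)CCCC(C)(C)[C@H]12 | intermediate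
16 | (13S)-7-(tert-butyldimethylsilyloxy)-6α,9α-epidioxy-13,16-epoxylabd-7-en-14-yne | O1O[C@H]2C(O[Si](C)(C)C(C)(C)C)=C(C)[C@]1(CC[C@]3(C#C)CO3)[C@@]1(C)CCCC(C)(C)[C@H]21 | intermediate
17 | (13S)-7-(tert-butyldimethylsilyloxy)-13,16-epoxy-9α-hydroxylabd-7-en-14-yn-6-one | O=C1C(O[Si](C)(C)C(C)(C)C)=C(C)[C@](O)(CC[C@]3(C#C)CO3)[C@@]2(C)CCCC(C)(C)[C@H]12 | intermediate
18 | (13R)-7-(tert-butyldimethylsilyloxy)-9α,13-epoxy-16-hydroxylabd-7-en-14-yn-6-one | O=C1C(O[Si](C)(C)C(C)(C)C)=C(C)[C@]2(CC[C@](CO)(C#C)O2)[C@@]2(C)CCCC(C)(C)[C@H]12 | intermediate (not isolated)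
19 | (13R)-7-(tert-butyldimethylsilyloxy)-9α,13-epoxy-16-(triethylsilyloxy)labd-7-en-14-yn-6-one | O=C1C(O[Si](C)(C)C(C)(C)C)=C(C)[C@]2(CC[C@](CO[Si](CC)(CC)CC)(C#C)O2)[C@@]2(C)CCCC(C)(C)[C@H]12 | intermediate
20 | (13R)-7-(tert-butyldimethylsilyloxy)-9α,13-epoxy-16-(triethylsilyloxy)labd-7-en-14-yn-6β-ol | O[C@@H]1C(O[Si](C)(C)C(C)(C)C)=C(C)[C@]2(CC[C@](CO[Si](CC)(CC)CC)(C#C)O2)[C@@]2(C)CCCC(C)(C)[C@H]12 | intermediate
21 | (13R)-6β-acetoxy-7-(tert-butyldimethylsilyloxy)-9α,13-epoxy-16-(triethylsilyloxy)labd-7-en-14-yne | CC(=O)O[C@@H]1C(O[Si](C)(C)C(C)(C)C)=C(C)[C@]2(CC[C@](CO[Si](CC)(CC)CC)(C#C)O2)[C@@]2(C)CCCC(C)(C)[C@H]12 | intermediate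
22 | (13R)-6β-acetoxy-9α,13-epoxy-16-hydroxylabd-14-yn-7-one (C17 α) | CC(=O)O[C@@H]1C(=O)[C@@H](C)[C@]2(CC[C@](CO)(C#C)O2)[C@@]2(C)CCCC(C)(C)[C@H]12 | intermediate
23 | (13R)-6β-acetoxy-9α,13:15,16-diepoxylabd-14-en-7-one (C17 α) | CC(=O)O[C@@H]1C(=O)[C@@H](C)[C@]2(CC[C@]3(C=COC3)O2)[C@@]2(C)CCCC(C)(C)[C@H]12 | target

Total step count: 16. Longest linear sequence: 16 steps, from (+)-sclareolide.

**Steps most likely to fail**

Step 10. Silyl transfer from O7 to the incoming oxygen (a silatropic ene reaction of the enol ether) or hydrogen-abstracting ene reaction at C11 or C17 may outrun the cycloaddition, and the silyloxy peroxide may decompose on handling. The fallback changes the activating group; it sets out from 13 and comes back at 17. The lithium dienolate 14 is O-acetylated with Ac2O to the dienyl acetate F1, whose acyl group cannot migrate to a peroxy oxygen and which makes the C6=C7 bond less ene-reactive. Sensitised photooxygenation under the conditions of step 10 then gives the acetoxy endoperoxide F2, and Et3N rearranges it to the acetoxy hydroxy enone F3. K2CO3 in MeOH at 0 °C cleaves the enol ester to the diosphenol F4, and t-BuMe2SiCl with imidazole silylates only the acidic enolic hydroxyl, which returns to 17.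

Step 12. The hindered tertiary C9 hydroxyl may attack too slowly, so that acid-induced ionisation at C13 with loss of configuration, 6-endo attack at C16, or Meinwald rearrangement of the epoxide takes over. The fallback activates the alkyne instead of the epoxide oxygen; it sets out from 17 and comes back at 18, which is silylated to 19 as before. With Cu(MeCN)4BF4, chiral 2,6-bis(4-phenyl-4,5-dihydro-1,3-oxazol-2-yl)pyridine (the enantiomer that gives the 13R ether) and iPr2NEt in THF, the ethynyl epoxide is expected to ionise through its copper acetylide to a copper allenylidene that accepts nucleophiles only at the propargylic carbon. The tethered 9-hydroxyl would then close the same tetrahydrofuran, with the C13 configuration chosen by the ligand enantiomer instead of by inversion; no compound outside the list is made (F0).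

Step 16. Vinylidene formation next to the quaternary propargylic carbon may be slow, and long exposure to Et3N may cause β-elimination of the C9 ether from the 7-ketone or epimerisation at C6. The fallback replaces the one-step cycloisomerisation by hydration and dehydration; it sets out from 22 and comes back at 23. Hydroboration of the terminal alkyne with dicyclohexylborane and oxidation with NaBO3·4H2O give the aldehyde, which closes on the C16 hydroxyl to the 15-hydroxy lactol F5. MsCl and Et3N at 0 → 25 °C convert it through the anomeric mesylate F6 into the enol ether 23 by elimination.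

**Further compounds**
F1 | step 10 | (13S)-7-acetoxy-13,16-epoxylabda-6,8-dien-14-yne | C1=C(OC(C)=O)C(C)=C(CC[C@]3(C#C)CO3)[C@@]2(C)CCCC(C)(C)[C@H]12
F2 | step 10 | (13S)-7-acetoxy-6α,9α-epidioxy-13,16-epoxylabd-7-en-14-yne | O1O[C@H]2C(OC(C)=O)=C(C)[C@]1(CC[C@]3(C#C)CO3)[C@@]1(C)CCCC(C)(C)[C@H]21
F3 | step 10 | (13S)-7-acetoxy-13,16-epoxy-9α-hydroxylabd-7-en-14-yn-6-one | O=C1C(OC(C)=O)=C(C)[C@](O)(CC[C@]3(C#C)CO3)[C@@]2(C)CCCC(C)(C)[C@H]12
F4 | step 10 | (13S)-13,16-epoxy-7,9α-dihydroxylabd-7-en-14-yn-6-one | O=C1C(O)=C(C)[C@](O)(CC[C@]3(C#C)CO3)[C@@]2(C)CCCC(C)(C)[C@H]12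
F0 | step 12 | none | none
F5 | step 16 | (13R)-6β-acetoxy-9α,13:15,16-diepoxy-15-hydroxylabdan-7-one (C15 epimers) | CC(=O)O[C@@H]1C(=O)[C@@H](C)[C@]2(CC[C@]3(CC(O)OC3)O2)[C@@]2(C)CCCC(C)(C)[C@H]12
F6 | step 16 | (13R)-6β-acetoxy-9α,13:15,16-diepoxy-15-(methanesulfonyloxy)labdan-7-one | CC(=O)O[C@@H]1C(=O)[C@@H](C)[C@]2(CC[C@]3(CC(OS(C)(=O)=O)OC3)O2)[C@@]2(C)CCCC(C)(C)[C@H]12
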